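The seven-membered ring is closed by joining C1, the tertiary carbinol carbon that carries the acyl side chain, to its ring neighbour C5, the ester-bearing CH. The route reads this 1,2-dioxygenated C1–C5 pair, with the C2 ketone on C1, as an allylic alcohol: an intramolecular Nozaki–Hiyama–Kishi reaction adds a C1 alkenyl triflate to a C5 aldehyde that sits on the preformed cis-α-methylene-γ-butyrolactone. One operation closes the cycloheptane, creates C5 and leaves a (Z)-exocyclic C1=C2 alkene; dihydroxylation anti to the C5 ester and oxidation at C2 then give the hydroxy ketone. The precursor is an open-chain enol triflate–lactone aldehyde made by Evans aldol and indium allylation.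

Key step: step 14

Atom labels used below: cycloheptane C1 (C–OH carrying the side chain), C5 (CH–O-ester), C6 (CH–O of the lactone), C7 (ring-fusion CH), C8 (CH2), C9 (CH–OH), C10 (CH–CH3); side chain C2 (C=O), C3 (CH2), C4 (CH–OH); lactone C11 (=CH2) and C12 (C=O). TBS = tert-butyldimethylsilyl, Tf = trifluoromethanesulfonyl.

Remark: metal enolates and organometallic species formed in situ (boron and potassium enolates, lithium acetylide, allylindium, alkenylchromium) are treated as reactive forms of the numbered compounds.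

Step 1
Reactants: 1 (S)-4-benzyl-3-propanoyl-1,3-oxazolidin-2-one; 2 3-(TBS-oxy)propanal
Product: 3 (S)-4-benzyl-3-[(2S,3R)-5-(TBS-oxy)-3-hydroxy-2-methylpentanoyl]-1,3-oxazolidin-2-one
Conditions: Bu2BOTf, Et3N, CH2Cl2, −78 to 0 °C; then 2, −78 to 0 °C; H2O2, MeOH, pH 7 buffer
Reagents that add atoms: none
Why: Evans syn aldol reaction: the (Z)-boron enolate of 1 adds through a Zimmerman–Traxler chair on the face away from the benzyl group, which sets C10 (S) and C9 (R) in the required syn relation.

Step 2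
Reactants: 3 aldol adduct
Product: 4 (2S,3R)-5-(TBS-oxy)-3-hydroxy-N-methoxy-N,2-dimethylpentanamide
Conditions: MeNH(OMe)·HCl, AlMe3, CH2Cl2, −20 to 0 °C
Reagents that add atoms: N,O-dimethylhydroxylamine hydrochloride, CNOC.Cl
Why: Weinreb transamidation of the β-hydroxy imide by the aluminium amide, assisted by the free hydroxyl, releases the auxiliary without touching C10.

Step 3
Reactants: 4 hydroxy Weinreb amide
Product: 5 (2S,3R)-3,5-bis(TBS-oxy)-N-methoxy-N,2-dimethylpentanamide
Conditions: TBSOTf, 2,6-lutidine, CH2Cl2, −78 to 0 °C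
Reagents that add atoms: tert-butyldimethylsilyl trifluoromethanesulfonate, CC(C)(C)[Si](C)(C)OS(=O)(=O)C(F)(F)F
Why: Standard silyl ether formation blocks the secondary C9 hydroxyl before the acetylide addition and the enolisation.

Step 4
Reactants: 6 (S)-but-3-yn-2-ol
Product: 7 (S)-3-(TBS-oxy)but-1-yne
Conditions: TBSCl, imidazole, CH2Cl2, 0 °C to rt
Reagents that add atoms: tert-butyldimethylsilyl chloride, CC(C)(C)[Si](C)(C)Cl
Why: Silyl ether formation; the C4 stereocentre (S) comes from the chiral pool and is not touched again.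

Step 5
Reactants: 7 silyl-protected butynol; 5 Weinreb amide
Product: 8 (2S,6S,7R)-2,7,9-tris(TBS-oxy)-6-methylnon-3-yn-5-one
Conditions: 7, n-BuLi, THF, −78 °C; then 5, −78 to 0 °C; aq. NH4Cl
Reagents that add atoms: none
Why: Acylation of the lithium acetylide by the Weinreb amide, whose chelated tetrahedral intermediate prevents over-addition and α-epimerisation.

Step 6
Reactants: 8 ynone
Product: 9 (2S,6S,7R)-2,7,9-tris(TBS-oxy)-6-methylnonan-5-one
Conditions: H2 (1 atm), Pd/C, EtOAc, rt
Reagents that add atoms: none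
Why: Heterogeneous hydrogenation saturates the ynone triple bond to the C2–C3 ethylene unit under neutral conditions that leave the ketone, the silyl ethers and C10 untouched.

Step 7
Reactants: 9 ketone
Product: 10 (2S,4Z,6S,7R)-2,7,9-tris(TBS-oxy)-6-methylnon-4-en-5-yl trifluoromethanesulfonate
Conditions: KN(SiMe3)2, THF, −78 °C; then PhNTf2, −78 to 0 °C
Reagents that add atoms: N-phenylbis(trifluoromethanesulfonimide), O=S(=O)(N(c1ccccc1)S(=O)(=O)C(F)(F)F)C(F)(F)F
Why: Kinetic deprotonation by the hindered amide base should take place at the C2 methylene and not at the C10 methine, and O-triflation of the (Z)-enolate (enol triflate synthesis) fixes the C1=C2 geometry with oxygen cis to C3.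

Step 8
Reactants: 10 enol triflate
Product: 11 (3R,4S,5Z,8S)-3,8-bis(TBS-oxy)-1-hydroxy-4-methylnon-5-en-5-yl trifluoromethanesulfonate
Conditions: HF·pyridine, pyridine, THF, 0 °C
Reagents that add atoms: none
Why: Fluoride desilylation is fastest at the unhindered primary ether, so buffered HF·pyridine at low temperature should free the C7 hydroxyl selectively.

Step 9
Reactants: 11 primary alcohol
Product: 12 (3R,4S,5Z,8S)-3,8-bis(TBS-oxy)-4-methyl-1-oxonon-5-en-5-yl trifluoromethanesulfonate
Conditions: Dess–Martin periodinane, NaHCO3, CH2Cl2, rt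
Reagents that add atoms: none
Why: Dess–Martin oxidation gives the β-silyloxy aldehyde without elimination or loss of the enol triflate.

Step 10
Reactants: 12 aldehyde; 13 methyl acrylate
Product: 14 methyl (5R,6S,7Z,10S)-5,10-bis(TBS-oxy)-3-hydroxy-6-methyl-2-methylidene-7-(trifluoromethanesulfonyloxy)undec-7-enoate (both C3 epimers, that is both epimers at C7 of the labels)
Conditions: quinuclidine (cat.), MeOH, rt
Reagents that add atoms: none
Why: Morita–Baylis–Hillman reaction, accelerated in methanol; the new carbinol centre is of no consequence because it becomes sp2 in the next step.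

Step 11
Reactants: 14 Morita–Baylis–Hillman adduct
Product: 15 methyl (2Z,5R,6S,7Z,10S)-2-(bromomethyl)-5,10-bis(TBS-oxy)-6-methyl-7-(trifluoromethanesulfonyloxy)undeca-2,7-dienoate
Conditions: NBS, Me2S, CH2Cl2, 0 °C to rt
Reagents that add atoms: N-bromosuccinimide, O=C1CCC(=O)N1Br
Why: Corey–Kim-type bromination of the allylic alcohol with allylic transposition (SN2′) gives the thermodynamically preferred (Z)-2-(bromomethyl)enoate.

Step 12
Reactants: 15 allylic bromide; 16 (S)-2,2-dimethyl-1,3-dioxolane-4-carbaldehyde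
Product: 18 (4S,5R)-5-[(S)-2,2-dimethyl-1,3-dioxolan-4-yl]-3-methylidene-4-[(2R,3S,4Z,7S)-2,7-bis(TBS-oxy)-3-methyl-4-(trifluoromethanesulfonyloxy)oct-4-en-1-yl]oxolan-2-one, via hydroxy ester 17 (not isolated)
Conditions: In powder, THF–H2O, rt; then PPTS (cat.), toluene, 50 °C
Reagents that add atoms: none
Why: Indium-mediated Barbier allylation: the allylindium from the (Z)-bromide reacts at C7 through a chair transition state to give the C6/C7 syn adduct, the aldehyde is attacked in the Felkin–Anh sense anti to the dioxolane oxygen (C6 R), and the syn hydroxy ester lactonises to the cis-4,5-disubstituted α-methylene lactone.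

Step 13
Reactants: 18 lactone acetonide
Product: 20 (2R,3S)-4-methylidene-5-oxo-3-[(2R,3S,4Z,7S)-2,7-bis(TBS-oxy)-3-methyl-4-(trifluoromethanesulfonyloxy)oct-4-en-1-yl]oxolane-2-carbaldehyde, via diol 19 (not isolated)
Conditions: H5IO6, EtOAc, rt
Reagents that add atoms: none
Why: Periodic acid first hydrolyses the terminal acetonide and then cleaves the glycol (glycol cleavage), which turns the former dioxolane carbon into the C5 aldehyde while the secondary silyl ethers should survive.

Step 14
Reactants: 20 enol triflate–lactone aldehyde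
Product: 21 cis-fused bicyclic allylic alcohol (5R,6R,7S,9R,10R,4S) with (Z)-exocyclic C1=C2 alkene and C5–OH trans to the lactone oxygen
Conditions: CrCl2 (10 equiv), NiCl2 (2 mol % of CrCl2), degassed DMF, rt, slow addition to 0.003 M
Reagents that add atoms: none
Why: Zerovalent nickel, generated from NiCl2 by CrCl2, inserts into the C1–OTf bond and transmetalates to a trivalent alkenylchromium species that adds to the C5 aldehyde; the closest known reaction type is the intramolecular Nozaki–Hiyama–Kishi reaction of alkenyl triflates used for medium carbocycles. The cycloheptane closes in a 7-exo-trig mode with retention of the alkene geometry, so that C3 ends up cis to C5. The cis-fused lactone holds C5 and C8 on one face of the five-membered ring and so places both reacting termini within reach. The new stereocentre C5 is controlled by C6: in the non-chelated arrangement (DMF-solvated chromium, weakly basic lactone oxygen) the C5=O dipole opposes the C6–O bond and the tethered nucleophile can only arrive from the C7 side, which should favour the C5 alcohol trans to the lactone oxygen, although this preference is not secure. The step needs chemoselectivity for the aldehyde over the lactone and the acrylate unit and no epimerisation at C6, both secured by the neutral, aldehyde-selective organochromium chemistry, with high dilution against oligomerisation.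

Step 15
Reactants: 21 allylic alcohol; 22 (S)-2-methylbutanoic acid
Product: 23 C5 (S)-2-methylbutanoate of 21
Conditions: DCC, DMAP (cat.), CH2Cl2, 0 °C to rt
Reagents that add atoms: none
Why: Steglich esterification acylates the only free hydroxyl with retention at C5 and, at low temperature, without epimerisation of the α-centre of the acid.

Step 16
Reactants: 23 allylic ester
Product: 24 C1,C2-diol (1R,2R,4S,5S,6R,7S,9R,10S) with the C1 hydroxyl trans to the C5 ester oxygen
Conditions: OsO4 (5 mol %), NMO, acetone–H2O, 0 °C to rt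
Reagents that add atoms: N-methylmorpholine N-oxide, C[N+]1([O-])CCOCC1; water, O
Why: Upjohn dihydroxylation: the electron-rich trisubstituted alkene should react before the electron-poor methylene lactone, and osmylation anti to the allylic C5 acyloxy group, which 1,3-allylic strain with the cis C3 methylene holds perpendicular to the alkene plane, sets the C1 hydroxyl trans to the C5 oxygen (the C2 centre is temporary).

Step 17
Reactants: 24 diol
Product: 25 bis-TBS ether of the target (C2 ketone, tertiary C1 hydroxyl)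
Conditions: (COCl)2, DMSO, CH2Cl2, −78 °C; then Et3N, −78 to −20 °C
Reagents that add atoms: none
Why: Swern oxidation converts the secondary C2 alcohol into the ketone, the tertiary C1 hydroxyl being inert and activated-DMSO conditions avoiding glycol cleavage.

Step 18
Reactants: 25 bis-silyl ether
Product: 26 CNP0291806.1 (1S,4S,5S,6R,7S,9R,10S; (S)-2-methylbutanoate)
Conditions: HF·pyridine, THF, 0 °C to rt
Reagents that add atoms: none
Why: Fluoride cleavage of both secondary silyl ethers under weakly acidic, non-basic conditions that should spare the β-hydroxy ketone, the tertiary α-ketol, the ester and the methylene lactone.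

Compound list

1 | (S)-4-benzyl-3-propanoyl-1,3-oxazolidin-2-one | CCC(=O)N1[C@@H](Cc2ccccc2)COC1=O | starting material
2 | 3-(tert-butyldimethylsilyloxy)propanal | CC(C)(C)[Si](C)(C)OCCC=O | starting material
3 | (S)-4-benzyl-3-[(2S,3R)-5-(TBS-oxy)-3-hydroxy-2-methylpentanoyl]-1,3-oxazolidin-2-one | CC(C)(C)[Si](C)(C)OCC[C@@H](O)[C@H](C)C(=O)N1[C@@H](Cc2ccccc2)COC1=O | intermediate
4 | (2S,3R)-5-(TBS-oxy)-3-hydroxy-N-methoxy-N,2-dimethylpentanamide | CC(C)(C)[Si](C)(C)OCC[C@@H](O)[C@H](C)C(=O)N(C)OC | intermediate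
5 | (2S,3R)-3,5-bis(TBS-oxy)-N-methoxy-N,2-dimethylpentanamide | CC(C)(C)[Si](C)(C)OCC[C@@H](O[Si](C)(C)C(C)(C)C)[C@H](C)C(=O)N(C)OC | intermediate
6 | (S)-but-3-yn-2-ol | C#C[C@H](C)O | starting material
7 | (S)-3-(TBS-oxy)but-1-yne | C#C[C@H](C)O[Si](C)(C)C(C)(C)C | intermediate
8 | (2S,6S,7R)-2,7,9-tris(TBS-oxy)-6-methylnon-3-yn-5-one | CC(C)(C)[Si](C)(C)OCC[C@@H](O[Si](C)(C)C(C)(C)C)[C@H](C)C(=O)C#C[C@H](C)O[Si](C)(C)C(C)(C)C | intermediate
9 | (2S,6S,7R)-2,7,9-tris(TBS-oxy)-6-methylnonan-5-one | CC(C)(C)[Si](C)(C)OCC[C@@H](O[Si](C)(C)C(C)(C)C)[C@H](C)C(=O)CC[C@H](C)O[Si](C)(C)C(C)(C)C | intermediate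
10 | (2S,4Z,6S,7R)-2,7,9-tris(TBS-oxy)-6-methylnon-4-en-5-yl trifluoromethanesulfonate | CC(C)(C)[Si](C)(C)OCC[C@@H](O[Si](C)(C)C(C)(C)C)[C@H](C)/C(OS(=O)(=O)C(F)(F)F)=C/C[C@H](C)O[Si](C)(C)C(C)(C)C | intermediate
11 | (3R,4S,5Z,8S)-3,8-bis(TBS-oxy)-1-hydroxy-4-methylnon-5-en-5-yl trifluoromethanesulfonate | OCC[C@@H](O[Si](C)(C)C(C)(C)C)[C@H](C)/C(OS(=O)(=O)C(F)(F)F)=C/C[C@H](C)O[Si](C)(C)C(C)(C)C | intermediate
12 | (3R,4S,5Z,8S)-3,8-bis(TBS-oxy)-4-methyl-1-oxonon-5-en-5-yl trifluoromethanesulfonate | O=CC[C@@H](O[Si](C)(C)C(C)(C)C)[C@H](C)/C(OS(=O)(=O)C(F)(F)F)=C/C[C@H](C)O[Si](C)(C)C(C)(C)C | intermediate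
13 | methyl acrylate | C=CC(=O)OC | starting material
14 | methyl (5R,6S,7Z,10S)-5,10-bis(TBS-oxy)-3-hydroxy-6-methyl-2-methylidene-7-(trifluoromethanesulfonyloxy)undec-7-enoate, both C3 epimers | C=C(C(=O)OC)C(O)C[C@@H](O[Si](C)(C)C(C)(C)C)[C@H](C)/C(OS(=O)(=O)C(F)(F)F)=C/C[C@H](C)O[Si](C)(C)C(C)(C)C | intermediate
15 | methyl (2Z,5R,6S,7Z,10S)-2-(bromomethyl)-5,10-bis(TBS-oxy)-6-methyl-7-(trifluoromethanesulfonyloxy)undeca-2,7-dienoate | COC(=O)/C(CBr)=C/C[C@@H](O[Si](C)(C)C(C)(C)C)[C@H](C)/C(OS(=O)(=O)C(F)(F)F)=C/C[C@H](C)O[Si](C)(C)C(C)(C)C | intermediate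
16 | (S)-2,2-dimethyl-1,3-dioxolane-4-carbaldehyde | O=C[C@@H]1COC(C)(C)O1 | starting material
17 | open-chain syn homoallylic alcohol methyl ester (C6 R, C7 S; hydroxy ester form of 18) | C=C(C(=O)OC)[C@@H]([C@@H](O)[C@@H]1COC(C)(C)O1)C[C@@H](O[Si](C)(C)C(C)(C)C)[C@H](C)/C(OS(=O)(=O)C(F)(F)F)=C/C[C@H](C)O[Si](C)(C)C(C)(C)C | intermediate (not isolated)
18 | (4S,5R)-5-[(S)-2,2-dimethyl-1,3-dioxolan-4-yl]-3-methylidene-4-[(2R,3S,4Z,7S)-2,7-bis(TBS-oxy)-3-methyl-4-(trifluoromethanesulfonyloxy)oct-4-en-1-yl]oxolan-2-one | C=C1C(=O)O[C@@H]([C@@H]2COC(C)(C)O2)[C@H]1C[C@@H](O[Si](C)(C)C(C)(C)C)[C@H](C)/C(OS(=O)(=O)C(F)(F)F)=C/C[C@H](C)O[Si](C)(C)C(C)(C)C | intermediate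
19 | (4S,5R)-5-[(S)-1,2-dihydroxyethyl] analogue of 18 (free diol) | C=C1C(=O)O[C@@H]([C@@H](O)CO)[C@H]1C[C@@H](O[Si](C)(C)C(C)(C)C)[C@H](C)/C(OS(=O)(=O)C(F)(F)F)=C/C[C@H](C)O[Si](C)(C)C(C)(C)C | intermediate (not isolated)
20 | (2R,3S)-4-methylidene-5-oxo-3-[(2R,3S,4Z,7S)-2,7-bis(TBS-oxy)-3-methyl-4-(trifluoromethanesulfonyloxy)oct-4-en-1-yl]oxolane-2-carbaldehyde | C=C1C(=O)O[C@@H](C=O)[C@H]1C[C@@H](O[Si](C)(C)C(C)(C)C)[C@H](C)/C(OS(=O)(=O)C(F)(F)F)=C/C[C@H](C)O[Si](C)(C)C(C)(C)C | intermediate
21 | cis-fused lactone–cycloheptane allylic alcohol (5R,6R,7S,9R,10R,4S), (Z)-C1=C2, C9 and C4 as TBS ethers, free C5–OH trans to the lactone oxygen | C=C1C(=O)O[C@@H]2[C@H]1C[C@@H](O[Si](C)(C)C(C)(C)C)[C@H](C)/C(=C/C[C@H](C)O[Si](C)(C)C(C)(C)C)[C@H]2O | intermediate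
22 | (S)-2-methylbutanoic acid | CC[C@H](C)C(=O)O | starting material
23 | C5 (S)-2-methylbutanoate of 21 | C=C1C(=O)O[C@@H]2[C@H]1C[C@@H](O[Si](C)(C)C(C)(C)C)[C@H](C)/C(=C/C[C@H](C)O[Si](C)(C)C(C)(C)C)[C@H]2OC(=O)[C@@H](C)CC | intermediate
24 | C1,C2-diol (1R,2R,4S,5S,6R,7S,9R,10S), C1–OH trans to the C5 ester oxygen, C9 and C4 as TBS ethers | C=C1C(=O)O[C@@H]2[C@H]1C[C@@H](O[Si](C)(C)C(C)(C)C)[C@H](C)[C@@](O)([C@H](O)C[C@H](C)O[Si](C)(C)C(C)(C)C)[C@H]2OC(=O)[C@@H](C)CC | intermediate
25 | C9,C4-bis-TBS ether of the target (1S,4S,5S,6R,7S,9R,10S) | C=C1C(=O)O[C@@H]2[C@H]1C[C@@H](O[Si](C)(C)C(C)(C)C)[C@H](C)[C@@](O)(C(=O)C[C@H](C)O[Si](C)(C)C(C)(C)C)[C@H]2OC(=O)[C@@H](C)CC | intermediate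
26 | CNP0291806.1 (1S,4S,5S,6R,7S,9R,10S; (S)-2-methylbutanoate) | C=C1C(=O)O[C@@H]2[C@H]1C[C@@H](O)[C@H](C)[C@@](O)(C(=O)C[C@H](C)O)[C@H]2OC(=O)[C@@H](C)CC | target

Total step count: 18. Longest linear sequence: 17 steps (1 to 26 through steps 1–3 and 5–18; step 4 is the side branch).

Steps most likely to fail

Step 14. What may go wrong: the alkenylchromium adds to the other face of the C5 aldehyde, because the polar Felkin–Anh and the dipole-opposed arrangements lead to opposite C5 epimers once the nucleophile is tethered through C7. Fallback: the same cyclisation is run from 20; if it gives mainly the C5-epimeric allylic alcohol F1, the acyl group is introduced with inversion by a Mitsunobu esterification of F1 with acid 22 (PPh3, DIAD, toluene, 0 °C to rt). C5 is then set by SN2 displacement instead of by the addition step, and the sequence comes back to the route at ester 23.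

Step 12. What may go wrong: low facial selectivity at the α-alkoxy aldehyde, or loss of the syn C6/C7 relation through equilibration of the allylindium geometry. Fallback: setting out from 14, acetylation (Ac2O, DMAP, CH2Cl2) gives the acetate F2. Copper-mediated SN2′ borylation (B2pin2, CuCl, KOAc, DMF, rt) then gives the primary allylboronate F3, with C8 cis to the CH2B group. Thermal allylboration of 16 (toluene, 80 °C) goes through a closed six-membered chair transition state, with the usual Felkin preference of allylboronates for this aldehyde, and acid lactonisation (PPTS) comes back to the route at lactone 18.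

Step 16. What may go wrong: competing osmylation of the methylene lactone, or attack of OsO4 on the upper face of the exocyclic alkene. Fallback: setting out from the free allylic alcohol 21, hydroxyl-directed epoxidation (VO(acac)2, t-BuOOH, CH2Cl2, 0 °C) touches only the allylic alkene and delivers oxygen to the face of the C5 hydroxyl, giving the epoxy alcohol F4. Steglich esterification with 22 (DCC, DMAP) gives the epoxy ester F5. Acid-catalysed hydrolysis (HClO4 cat., THF–H2O, 0 °C) opens the epoxide at the tertiary C1 with inversion, which places the C1 hydroxyl trans to the C5 oxygen in the C2-epimeric diol F6. Swern oxidation as in step 17 comes back to the route at ketone 25.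

Further compounds

F1 | step 14 | C5 epimer of 21 (C5–OH cis to the lactone oxygen) | C=C1C(=O)O[C@@H]2[C@H]1C[C@@H](O[Si](C)(C)C(C)(C)C)[C@H](C)/C(=C/C[C@H](C)O[Si](C)(C)C(C)(C)C)[C@@H]2O
F2 | step 12 | acetate of Morita–Baylis–Hillman adduct 14 | C=C(C(=O)OC)C(OC(C)=O)C[C@@H](O[Si](C)(C)C(C)(C)C)[C@H](C)/C(OS(=O)(=O)C(F)(F)F)=C/C[C@H](C)O[Si](C)(C)C(C)(C)C
F3 | step 12 | methyl (2E,5R,6S,7Z,10S)-2-[(pinacolatoboryl)methyl]-5,10-bis(TBS-oxy)-6-methyl-7-(trifluoromethanesulfonyloxy)undeca-2,7-dienoate | COC(=O)/C(CB1OC(C)(C)C(C)(C)O1)=C/C[C@@H](O[Si](C)(C)C(C)(C)C)[C@H](C)/C(OS(=O)(=O)C(F)(F)F)=C/C[C@H](C)O[Si](C)(C)C(C)(C)C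
F4 | step 16 | C1,C2-spiro-epoxide of 21 with the epoxide oxygen on the face of the C5 hydroxyl | C=C1C(=O)O[C@@H]2[C@H]1C[C@@H](O[Si](C)(C)C(C)(C)C)[C@H](C)[C@@]3(O[C@H]3C[C@H](C)O[Si](C)(C)C(C)(C)C)[C@H]2O
F5 | step 16 | C5 (S)-2-methylbutanoate of F4 | C=C1C(=O)O[C@@H]2[C@H]1C[C@@H](O[Si](C)(C)C(C)(C)C)[C@H](C)[C@@]3(O[C@H]3C[C@H](C)O[Si](C)(C)C(C)(C)C)[C@H]2OC(=O)[C@@H](C)CC
F6 | step 16 | C2 epimer of diol 24 | C=C1C(=O)O[C@@H]2[C@H]1C[C@@H](O[Si](C)(C)C(C)(C)C)[C@H](C)[C@@](O)([C@@H](O)C[C@H](C)O[Si](C)(C)C(C)(C)C)[C@H]2OC(=O)[C@@H](C)CC
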